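Ring C, the propanoyl-bearing cyclohexadienone ring, is disconnected at the bond between its gem-dimethyl carbon and the enolised carbonyl carbon that neighbours the bridging methylene. That ring is not derived from a phloroglucinol: it is built from an acyclic β-ethoxy enoyl chloride and an ynol ether that already carries the future bridge as CH2SPh. In one thermal operation a vinylketene, a [2+2] adduct and a dienylketene follow one another, and 6π closure onto the isopropylidene terminus gives the non-aromatisable 6,6-dimethyl dienone with all ring oxygens in place. The step exploits the quaternary C(CH3)2 carbon and the 1,3,5-oxygen pattern of ring C. Acylation and two methylene couplings complete the trimer.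

Key step: step 4

Remark on the chemistry: the enolised cyclic triketone rings are drawn as one tautomer each; the target has no stereocentre, and the only chiral intermediate (8) is racemic and transient.

Step 1
Reactants: 1 ethyl 4-methyl-3-oxopentanoate
Product: 2 ethyl (2E)-3-ethoxy-4-methylpent-2-enoate
Conditions: HC(OEt)3, cat. H2SO4, EtOH, rt; then distil
Reagents that add atoms: triethyl orthoformate CCOC(OCC)OCC
Why: Acid-catalysed ketalisation of the ketone with the orthoester followed by loss of ethanol (enol ether formation from a β-keto ester) should give the conjugated β-ethoxy enoate, the E isomer being expected because the double bond settles in conjugation with the ester; the geometry is not carried into the target.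

Step 2
Reactants: 2 ethyl (2E)-3-ethoxy-4-methylpent-2-enoate
Product: 3 (2E)-3-ethoxy-4-methylpent-2-enoic acid
Conditions: KOH, EtOH/H2O, 50 °C; then aq. HCl to pH 3, 0 °C
Reagents that add atoms: potassium hydroxide [K+].[OH-]
Why: Saponification of the ester should leave the base-stable β-alkoxy acrylate unit intact, and brief cold acidification frees the acid without hydrolysing the enol ether.

Step 3
Reactants: 4 ethoxyacetylene
Product: 5 [(3-ethoxyprop-2-yn-1-yl)sulfanyl]benzene
Conditions: n-BuLi, THF, −78 °C; then PhSCH2Cl, −78 °C to rt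
Reagents that add atoms: chloromethyl phenyl sulfide ClCSc1ccccc1
Why: Deprotonation of the terminal alkyne and SN2 alkylation of the lithium acetylide with the highly reactive α-chloro sulfide should install the CH2SPh group that later becomes the methylene bridge.

Step 4
Reactants: 3 (2E)-3-ethoxy-4-methylpent-2-enoic acid, 5 [(3-ethoxyprop-2-yn-1-yl)sulfanyl]benzene
Product: 10 3,5-diethoxy-6,6-dimethyl-2-[(phenylsulfanyl)methyl]cyclohexa-2,4-dien-1-one, via acid chloride 6 (not isolated), via vinylketene 7 (not isolated), via alkenylcyclobutenone 8 (not isolated), via dienylketene 9 (not isolated)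
Conditions: (COCl)2, cat. DMF, CH2Cl2, 0 °C to rt, evaporate; then added slowly to 5 and Et3N, toluene, 50 to 90 °C, dark
Reagents that add atoms: none
Why: After conversion of 3 into 6, Et3N removes HCl in a 1,4-sense to give vinylketene 7, the polarised ynol ether 5 adds to its ketene C=C bond in a regioselective [2+2] cycloaddition (the alkyne carbon remote from oxygen bonds to the ketene carbonyl carbon) to give 8, and reversible conrotatory 4π opening of 8 gives dienylketene 9. The six-membered carbocycle is then closed by a thermal disrotatory 6π electrocyclisation in which the ketene carbon bonds to the isopropylidene carbon, so the C(=O)–C(CH3)2 bond is made in the ring-closing event and, that carbon being quaternary, the dienone cannot tautomerise to a phenol. The closest known reaction type is the vinylketene–ynol ether (Danheiser) benzannulation, whose last event is the thermal reverse of the photochemical ring opening of 6,6-disubstituted cyclohexa-2,4-dienones. No stereocentre results, because the one in 8 is lost on ring opening and the new quaternary carbon bears two identical methyl groups. The step needs the ketene and alkenyl groups cis across C3=C4 of 9, which is secured because the unproductive outward opening of 8 is reversible while the closure is not, and it needs CH2SPh beside the ketene carbon, which the ynol ether polarity secures. As a result the new bond is flanked by the carbon that carries the future bridging methylene, and the donor ethoxy groups at C3 and C5 make the isopropylidene terminus nucleophilic towards the ketene.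

Step 5
Reactants: 10 3,5-diethoxy-6,6-dimethyl-2-[(phenylsulfanyl)methyl]cyclohexa-2,4-dien-1-one
Product: 11 3,5-dihydroxy-4,4-dimethyl-2-[(phenylsulfanyl)methyl]cyclohexa-2,5-dien-1-one
Conditions: 2 M aq. HCl, THF, 50 °C
Reagents that add atoms: water O
Why: Acid hydrolysis of the vinylogous ester and of the dienol ether should give the enolised cyclic triketone, the aryl alkyl sulfide being inert to aqueous acid because thiophenol can leave only from an enolate.

Step 6
Reactants: 11 3,5-dihydroxy-4,4-dimethyl-2-[(phenylsulfanyl)methyl]cyclohexa-2,5-dien-1-one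
Product: 13 3,5-dihydroxy-4,4-dimethyl-2-[(phenylsulfanyl)methyl]-6-propanoylcyclohexa-2,5-dien-1-one, via difluoroboron chelate 12 (not isolated)
Conditions: (EtCO)2O, BF3·OEt2, 60 °C; then NaOAc, MeOH/H2O, 60 °C
Reagents that add atoms: propanoic anhydride CCC(=O)OC(=O)CC
Why: Lewis-acid-mediated C-acylation of an enolised cyclic 1,3-dione (the way acylfilicinic acids are made from filicinic acid) should take place at C6, the only free ring carbon, the acidic medium keeping the base-releasable sulfide in place, and the difluoroboron chelate 12 is cleaved on the buffered work-up.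

Step 7
Reactants: 14 1-(2,4,6-trihydroxyphenyl)ethan-1-one
Product: 15 2-acetyl-3,5-dihydroxy-4,4-dimethylcyclohexa-2,5-dien-1-one (acetylfilicinic acid)
Conditions: NaOMe, MeI (2 equiv), MeOH, 0 °C to rt; then aq. HCl
Reagents that add atoms: iodomethane CI
Why: Base-mediated dearomatising C-methylation of the acylphloroglucinol should place two methyl groups on one ring carbon, a known entry to acylfilicinic acids, with the amount of iodomethane limited to suppress tri- and tetramethylation.

Step 8
Reactants: 16 benzene-1,3,5-triol (phloroglucinol)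
Product: 17 1-(2,4,6-trihydroxyphenyl)butan-1-one
Conditions: butanoyl chloride, AlCl3, PhNO2, 65 °C; then ice, aq. HCl
Reagents that add atoms: butanoyl chloride CCCC(=O)Cl
Why: Friedel–Crafts acylation of phloroglucinol should stop at the monoketone because the first acyl group deactivates the ring.

Step 9
Reactants: 15 2-acetyl-3,5-dihydroxy-4,4-dimethylcyclohexa-2,5-dien-1-one, 17 1-(2,4,6-trihydroxyphenyl)butan-1-one
Product: 20 1-[3-[(5-acetyl-2,4-dihydroxy-3,3-dimethyl-6-oxocyclohexa-1,4-dien-1-yl)methyl]-2,4,6-trihydroxyphenyl]butan-1-one, via Mannich base 18 (not isolated), via methylene trione 19 (not isolated)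
Conditions: [Me2N=CH2]I (1 equiv), MeCN, rt; then 17 (3 equiv), 70 °C
Reagents that add atoms: N,N-dimethylmethyleneiminium iodide C=[N+](C)C.[I-]
Why: Mannich reaction of the iminium salt at the only free ring carbon of 15 gives 18, which on heating loses dimethylamine (retro-Michael) to the methylene trione 19, and this is trapped in a Michael-type Friedel–Crafts alkylation by the electron-rich ring of 17, used in excess so that only one of its two equivalent positions reacts.

Step 10
Reactants: 13 3,5-dihydroxy-4,4-dimethyl-2-[(phenylsulfanyl)methyl]-6-propanoylcyclohexa-2,5-dien-1-one, 20 1-[3-[(5-acetyl-2,4-dihydroxy-3,3-dimethyl-6-oxocyclohexa-1,4-dien-1-yl)methyl]-2,4,6-trihydroxyphenyl]butan-1-one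
Product: 22 1-[3-[(5-acetyl-2,4-dihydroxy-3,3-dimethyl-6-oxocyclohexa-1,4-dien-1-yl)methyl]-5-[(2,4-dihydroxy-3,3-dimethyl-6-oxo-5-propanoylcyclohexa-1,4-dien-1-yl)methyl]-2,4,6-trihydroxyphenyl]butan-1-one (target), via methylene trione 21 (not isolated)
Conditions: iPr2NEt, MeCN, 40 °C, argon; then aq. citric acid
Reagents that add atoms: none
Why: The amine base turns 13 into its enolate, which releases thiophenolate reversibly (retro-thia-Michael, E1cB) to the methylene trione 21, and irreversible Michael-type C-alkylation at the single free aromatic carbon of 20 followed by re-aromatisation should give the target, mild base and temperature being chosen to avoid exchange of the methylene bridges.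

Compound list
1 | ethyl 4-methyl-3-oxopentanoate | CCOC(=O)CC(=O)C(C)C | starting material
2 | ethyl (2E)-3-ethoxy-4-methylpent-2-enoate | CCOC(=O)/C=C(/OCC)C(C)C | intermediate
3 | (2E)-3-ethoxy-4-methylpent-2-enoic acid | OC(=O)/C=C(/OCC)C(C)C | intermediate
4 | ethoxyacetylene | C#COCC | starting material
5 | [(3-ethoxyprop-2-yn-1-yl)sulfanyl]benzene | CCOC#CCSc1ccccc1 | intermediate
6 | (2E)-3-ethoxy-4-methylpent-2-enoyl chloride | ClC(=O)/C=C(/OCC)C(C)C | intermediate
7 | 3-ethoxy-4-methylpenta-1,3-dien-1-one (vinylketene) | O=C=CC(OCC)=C(C)C | intermediate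
8 | 3-ethoxy-4-(1-ethoxy-2-methylprop-1-en-1-yl)-2-[(phenylsulfanyl)methyl]cyclobut-2-en-1-one (racemic) | O=C1C(CSc2ccccc2)=C(OCC)C1C(OCC)=C(C)C | intermediate
9 | 3,5-diethoxy-6-methyl-2-[(phenylsulfanyl)methyl]hepta-1,3,5-trien-1-one (dienylketene, ketene carbon and C5 cis across C3=C4) | O=C=C(CSc1ccccc1)/C(OCC)=C\C(OCC)=C(C)C | intermediate
10 | 3,5-diethoxy-6,6-dimethyl-2-[(phenylsulfanyl)methyl]cyclohexa-2,4-dien-1-one | O=C1C(CSc2ccccc2)=C(OCC)C=C(OCC)C1(C)C | intermediate
11 | 3,5-dihydroxy-4,4-dimethyl-2-[(phenylsulfanyl)methyl]cyclohexa-2,5-dien-1-one | CC1(C)C(O)=CC(=O)C(CSc2ccccc2)=C1O | intermediate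
12 | difluoroboron chelate of 13 (2,2-difluoro-1,3,2-dioxaborinine across the propanoyl oxygen and the neighbouring ring oxygen) | CCC1=[O+][B-](F)(F)OC2=C1C(=O)C(CSc1ccccc1)=C(O)C2(C)C | intermediate
13 | 3,5-dihydroxy-4,4-dimethyl-2-[(phenylsulfanyl)methyl]-6-propanoylcyclohexa-2,5-dien-1-one | CCC(=O)C1=C(O)C(C)(C)C(O)=C(CSc2ccccc2)C1=O | intermediate
14 | 1-(2,4,6-trihydroxyphenyl)ethan-1-one | CC(=O)c1c(O)cc(O)cc1O | starting material
15 | 2-acetyl-3,5-dihydroxy-4,4-dimethylcyclohexa-2,5-dien-1-one (acetylfilicinic acid) | CC(=O)C1=C(O)C(C)(C)C(O)=CC1=O | intermediate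
16 | benzene-1,3,5-triol (phloroglucinol) | Oc1cc(O)cc(O)c1 | starting material
17 | 1-(2,4,6-trihydroxyphenyl)butan-1-one | CCCC(=O)c1c(O)cc(O)cc1O | intermediate
18 | 2-acetyl-6-[(dimethylamino)methyl]-3,5-dihydroxy-4,4-dimethylcyclohexa-2,5-dien-1-one (Mannich base) | CC(=O)C1=C(O)C(C)(C)C(O)=C(CN(C)C)C1=O | intermediate
19 | 2-acetyl-3-hydroxy-4,4-dimethyl-6-methylidenecyclohex-2-ene-1,5-dione | CC(=O)C1=C(O)C(C)(C)C(=O)C(=C)C1=O | intermediate
20 | 1-[3-[(5-acetyl-2,4-dihydroxy-3,3-dimethyl-6-oxocyclohexa-1,4-dien-1-yl)methyl]-2,4,6-trihydroxyphenyl]butan-1-one | CCCC(=O)c1c(O)cc(O)c(CC2=C(O)C(C)(C)C(O)=C(C(C)=O)C2=O)c1O | intermediate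
21 | 3-hydroxy-4,4-dimethyl-6-methylidene-2-propanoylcyclohex-2-ene-1,5-dione | CCC(=O)C1=C(O)C(C)(C)C(=O)C(=C)C1=O | intermediate
22 | 1-[3-[(5-acetyl-2,4-dihydroxy-3,3-dimethyl-6-oxocyclohexa-1,4-dien-1-yl)methyl]-5-[(2,4-dihydroxy-3,3-dimethyl-6-oxo-5-propanoylcyclohexa-1,4-dien-1-yl)methyl]-2,4,6-trihydroxyphenyl]butan-1-one | CCCC(=O)c1c(O)c(CC2=C(O)C(C)(C)C(O)=C(C(C)=O)C2=O)c(O)c(CC2=C(O)C(C)(C)C(O)=C(C(=O)CC)C2=O)c1O | target

Total step count: 10. Longest linear sequence: 6 steps (steps 1, 2, 4, 5, 6 and 10).

Steps most likely to fail

1. Step 4. The vinylketene may oligomerise in the presence of the amine and its hydrochloride before the ynol ether intercepts it, or the ynol ether may be hydrochlorinated. The fallback sets out from 4 and returns at 10. Isobutyryl chloride and Et3N give dimethylketene F1, which adds to ethoxyacetylene 4 in a [2+2] cycloaddition to give 3-ethoxy-4,4-dimethylcyclobut-2-en-1-one F2. Distilled F2 is heated with 5 in toluene at 100 °C without amine; electrocyclic 4π opening of F2 delivers vinylketene 7 at low stationary concentration, and the sequence runs on through 8 and 9 to 10 by the same 6π closure.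

2. Step 10. Return of thiophenolate to the methylene trione may outrun the C-alkylation, or the base may induce exchange of the methylene bridges between the rings. The fallback sets out from 13 and returns at 22. Compound 13 is oxidised with mCPBA (1 equiv, CH2Cl2, −78 °C) to the sulfoxide 3,5-dihydroxy-4,4-dimethyl-2-[(phenylsulfinyl)methyl]-6-propanoylcyclohexa-2,5-dien-1-one F3. Compound 20 and NaHCO3 are then added, and on warming F3 loses benzenesulfenic acid irreversibly to give 21, which 20 traps to give 22.

3. Step 6. The Lewis acid may ionise the C–S bond, or acylation may stop at oxygen. The fallback sets out from 11 and returns at 13. Compound 11 is O-acylated with propanoyl chloride and pyridine at −20 °C to the enol ester 5-hydroxy-6,6-dimethyl-3-oxo-4-[(phenylsulfanyl)methyl]cyclohexa-1,4-dien-1-yl propanoate F4. Catalytic DMAP then transfers the acyl group from oxygen to the free ring carbon (O-to-C acyl migration) to give 13.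

Further compounds
F1 | step 4 | dimethylketene | CC(C)=C=O
F2 | step 4 | 3-ethoxy-4,4-dimethylcyclobut-2-en-1-one | CCOC1=CC(=O)C1(C)C
F3 | step 10 | 3,5-dihydroxy-4,4-dimethyl-2-[(phenylsulfinyl)methyl]-6-propanoylcyclohexa-2,5-dien-1-one | CCC(=O)C1=C(O)C(C)(C)C(O)=C(CS(=O)c2ccccc2)C1=O
F4 | step 6 | 5-hydroxy-6,6-dimethyl-3-oxo-4-[(phenylsulfanyl)methyl]cyclohexa-1,4-dien-1-yl propanoate | CCC(=O)OC1=CC(=O)C(CSc2ccccc2)=C(O)C1(C)C
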